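**Plan**

1. Numbering: chain C1 (benzylic CH2) to C12 (CH2 on the furan). Cuts: C7–C8 (vinyl carbon to CH2) by undoing a syn-carbomagnesiation, then C1–C2 and C3–CH3 (carboalumination/benzyl coupling), C4–C5 (propargylation of but-2-ynal) and C12–furan C2 (γ-alkylation of a silyloxyfuran).
2. Enabling feature: the free C5 hydroxyl sits on the carbon next to the C6=C7 olefin, so C6/C7 can be carried as an alkyne (a but-2-ynyl carbinol) whose magnesium alkoxide steers the incoming chain to C7 and the metal to C6.
3. Forward: benzyl bromide 3 + diynol 8 give left fragment 10; homoprenyl bromide gives dibromide 13, butenolide 16 and furan 18 (the only ring made, by reductive aromatisation); 10 + 18 give 22, then desilylation to 23.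
4. Stereochemistry: C5 (R) from a chiral phosphoric acid catalysed propargylation; 2E from syn-carboalumination; 6E from syn-carbomagnesiation; 10E from SeO2 oxidation of the E-methyl group.

Key step: step 11

Remark: the target is read as the (2E,5R,6E,10E) isomer; the free hydroquinone is air-sensitive, so it stays silylated until the last step.

Step 1
Reactants: 1 2,6-dimethylbenzene-1,4-diol
Product: 2 1,4-bis(tert-butyldimethylsilyloxy)-2,6-dimethylbenzene
Conditions: TBSCl (2.5 equiv), imidazole, DMF, 50 °C, N2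
Reagents that add atoms: tert-butyldimethylsilyl chloride, CC(C)(C)[Si](C)(C)Cl
Why: Silyl ether formation on both phenols (the OH flanked by two methyls needs gentle heating) gives a hydroquinone mask that should tolerate alanes, Pd and Grignard reagents and falls to fluoride at the end.

Step 2
Reactants: 2 1,4-bis(tert-butyldimethylsilyloxy)-2,6-dimethylbenzene
Product: 3 1,4-bis(tert-butyldimethylsilyloxy)-2-(bromomethyl)-6-methylbenzene
Conditions: NBS (0.9 equiv), AIBN (cat.), PhCF3, 80 °C
Reagents that add atoms: N-bromosuccinimide, O=C1CCC(=O)N1Br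
Why: Wohl–Ziegler benzylic bromination; the two methyl groups are equivalent by symmetry, so mono-bromination with sub-stoichiometric NBS can give only one bromide, and the bulky silyloxy groups shield the free ring positions from electrophilic bromination.

Step 3
Reactants: 4 but-2-yn-1-ol
Product: 5 but-2-ynal
Conditions: MnO2 (activated, excess), CH2Cl2, rt; filtered and used as a solution
Reagents that add atoms: none
Why: MnO2 oxidises the propargylic alcohol selectively to the ynal without over-oxidation, and the volatile aldehyde is not concentrated.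

Step 4
Reactants: 5 but-2-ynal; 6 allenylboronic acid pinacol ester
Product: 8 (4R)-hepta-1,5-diyn-4-ol, via borate ester 7 (not isolated)
Conditions: (R)-TRIP (10 mol%), 4 Å MS, toluene, −20 °C; then aq. NaHCO3
Reagents that add atoms: none
Why: Chiral phosphoric acid catalysed propargylation by the allenylboronate through a closed six-membered SE2' transition state; (R)-TRIP is expected to direct attack to the Re face of the aldehyde, which gives the (R)-carbinol (O > alkynyl > CH2), and the borate is hydrolysed on work-up.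

Step 5
Reactants: 8 (4R)-hepta-1,5-diyn-4-ol; 3 1,4-bis(tert-butyldimethylsilyloxy)-2-(bromomethyl)-6-methylbenzene
Product: 10 (4R,6E)-8-[2,5-bis(tert-butyldimethylsilyloxy)-3-methylphenyl]-6-methyloct-6-en-2-yn-4-ol, via alkenylalane 9 (not isolated)
Conditions: 8 (1.3 equiv), Me3Al (3 equiv), Cp2ZrCl2 (0.25 equiv), CH2Cl2, 0 °C → rt; volatiles removed; then 3, Pd(PPh3)4 (5 mol%), THF, rt; aq. Rochelle salt
Reagents that add atoms: trimethylaluminium, C[Al](C)C
Why: Negishi zirconium-catalysed syn-carboalumination of the terminal alkyne (methyl to the internal carbon, aluminium to the terminus, the internal alkyne being far slower) followed by Pd-catalysed alkenylalane–benzyl bromide cross-coupling with retention should set the 6E olefin of 10 and the aryl–CH2 bond in one flask without touching the carbinol centre.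

Step 6
Reactants: 11 5-bromo-2-methylpent-2-ene
Product: 12 (2E)-5-bromo-2-methylpent-2-en-1-ol
Conditions: SeO2 (0.3 equiv), t-BuOOH (3 equiv), salicylic acid (cat.), CH2Cl2, rt
Reagents that add atoms: tert-butyl hydroperoxide, CC(C)(C)OO
Why: SeO2 allylic oxidation (ene reaction, then [2,3]-sigmatropic shift) hydroxylates the E-methyl group of a trisubstituted olefin selectively and should leave the primary bromide untouched.

Step 7
Reactants: 12 (2E)-5-bromo-2-methylpent-2-en-1-ol
Product: 13 (2E)-1,5-dibromo-2-methylpent-2-ene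
Conditions: PBr3 (0.4 equiv), Et2O, 0 °C
Reagents that add atoms: phosphorus tribromide, BrP(Br)Br
Why: PBr3 converts a primary allylic alcohol to the bromide at 0 °C without allylic transposition or loss of olefin geometry, as in the standard preparation of geranyl bromide.

Step 8
Reactants: 14 3-methylfuran-2(5H)-one
Product: 15 3-methyl-2-(trimethylsilyloxy)furan
Conditions: TMSOTf (1.1 equiv), Et3N, CH2Cl2, 0 °C
Reagents that add atoms: trimethylsilyl trifluoromethanesulfonate, C[Si](C)(C)OS(=O)(=O)C(F)(F)F
Why: Soft enolisation and O-silylation of the butenolide gives the aromatic 2-silyloxyfuran, a dienolate equivalent that is nucleophilic at C5.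

Step 9
Reactants: 15 3-methyl-2-(trimethylsilyloxy)furan; 13 (2E)-1,5-dibromo-2-methylpent-2-ene
Product: 16 5-[(2E)-5-bromo-2-methylpent-2-en-1-yl]-3-methylfuran-2(5H)-one (racemic)
Conditions: AgOCOCF3 (1.1 equiv), CH2Cl2, −78 → −20 °C
Reagents that add atoms: none
Why: Silver-promoted γ-alkylation of a 2-silyloxyfuran; the silver ion activates only the allylic bromide, the furan attacks through C5 at the less hindered primary allyl terminus so that the trisubstituted E-olefin is kept, and the new C5 centre of the lactone is racemic and is erased in step 10.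

Step 10
Reactants: 16 5-[(2E)-5-bromo-2-methylpent-2-en-1-yl]-3-methylfuran-2(5H)-one
Product: 18 2-[(2E)-5-bromo-2-methylpent-2-en-1-yl]-4-methylfuran, via lactol 17 (not isolated)
Conditions: i-Bu2AlH (1.2 equiv), CH2Cl2, −78 °C; then 1 M aq. H2SO4, Et2O, 0 °C → rt
Reagents that add atoms: none
Why: Reductive aromatisation of a 2(5H)-furanone; i-Bu2AlH reduces the lactone to the lactol, which loses water on acidic work-up to give the 2,4-disubstituted furan regiospecifically, the alkyl bromide and olefin being inert at −78 °C.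

Step 11
Reactants: 10 (4R,6E)-8-[2,5-bis(tert-butyldimethylsilyloxy)-3-methylphenyl]-6-methyloct-6-en-2-yn-4-ol; 18 2-[(2E)-5-bromo-2-methylpent-2-en-1-yl]-4-methylfuran
Product: 22 (2E,5R,6E,10E)-1-[2,5-bis(tert-butyldimethylsilyloxy)-3-methylphenyl]-3,7,11-trimethyl-12-(4-methylfuran-2-yl)dodeca-2,6,10-trien-5-ol, via Grignard reagent 19 (not isolated), via magnesium alkoxide 20 (not isolated), via alkenylmagnesium 21 (not isolated)
Conditions: 18, Mg, THF, rt (gives 19); 10, MeMgBr (1.0 equiv), THF, −78 → 0 °C (gives 20); then 19 (2.5 equiv), Fe(acac)3 (15 mol%), THF, −20 → 0 °C; aq. NH4Cl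
Reagents that add atoms: none
Why: The bromomagnesium alkoxide 20 binds the alkyl–iron species formed from Fe(acac)3 and Grignard reagent 19 and delivers the alkyl group across the C6≡C7 triple bond by syn-carbometalation, the chain going to the distal, methyl-bearing C7 and the metal to C6 next to the alkoxide oxygen; transmetalation to magnesium gives alkenyl Grignard 21 and returns the iron catalyst, and protonation on work-up proceeds with retention. The closest known reaction type is the iron-catalysed, alkoxide-directed carbomagnesiation of propargylic alcohols with alkyl Grignard reagents, which gives trisubstituted allylic alcohols with this regio- and syn-stereochemistry. No ring is closed and no new stereocentre is made; the C5 carbinol from step 4 is carried through as its alkoxide and cannot epimerise. Syn addition places the incoming chain cis to the new vinyl hydrogen and therefore trans to C5, with the existing methyl cis to the carbinol, which is the required 6E geometry. Regiocontrol rests on the C5 alkoxide, since the methyl-capped alkyne has no other strong bias, and chemoselectivity on the fact that only the alkyne is tethered to an alkoxide: the trisubstituted olefins, the aryl silyl ethers and the furan carry no directing group and should be inert to Grignard reagents at 0 °C.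

Step 12
Reactants: 22 (2E,5R,6E,10E)-1-[2,5-bis(tert-butyldimethylsilyloxy)-3-methylphenyl]-3,7,11-trimethyl-12-(4-methylfuran-2-yl)dodeca-2,6,10-trien-5-ol
Product: 23 2-[(2E,5R,6E,10E)-5-hydroxy-3,7,11-trimethyl-12-(4-methylfuran-2-yl)dodeca-2,6,10-trien-1-yl]-6-methylbenzene-1,4-diol
Conditions: Bu4NF (2.2 equiv), AcOH (2.2 equiv), degassed THF, 0 °C, Ar; aq. NH4Cl/Na2S2O4 wash
Reagents that add atoms: none
Why: Fluoride-mediated cleavage of the two aryl silyl ethers, with acetic acid buffering the phenoxides and air excluded so that the hydroquinone is not oxidised; no olefin or stereocentre is touched.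

**Compound list**

1 | 2,6-dimethylbenzene-1,4-diol | Cc1cc(O)cc(C)c1O | starting material
2 | 1,4-bis(tert-butyldimethylsilyloxy)-2,6-dimethylbenzene | Cc1cc(O[Si](C)(C)C(C)(C)C)cc(C)c1O[Si](C)(C)C(C)(C)C | intermediate
3 | 1,4-bis(tert-butyldimethylsilyloxy)-2-(bromomethyl)-6-methylbenzene | BrCc1cc(O[Si](C)(C)C(C)(C)C)cc(C)c1O[Si](C)(C)C(C)(C)C | intermediate
4 | but-2-yn-1-ol | CC#CCO | starting material
5 | but-2-ynal | CC#CC=O | intermediate
6 | allenylboronic acid pinacol ester (4,4,5,5-tetramethyl-2-(propa-1,2-dien-1-yl)-1,3,2-dioxaborolane) | C=C=CB1OC(C)(C)C(C)(C)O1 | starting material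
7 | 2-[(4R)-hepta-1,5-diyn-4-yloxy]-4,4,5,5-tetramethyl-1,3,2-dioxaborolane | CC#C[C@H](OB1OC(C)(C)C(C)(C)O1)CC#C | intermediate (not isolated)
8 | (4R)-hepta-1,5-diyn-4-ol | CC#C[C@H](O)CC#C | intermediate
9 | [(1E,4R)-4-(dimethylalumanyloxy)-2-methylhept-1-en-5-yn-1-yl]dimethylalumane | CC#C[C@H](O[Al](C)C)C/C(C)=C/[Al](C)C | intermediate (not isolated)
10 | (4R,6E)-8-[2,5-bis(tert-butyldimethylsilyloxy)-3-methylphenyl]-6-methyloct-6-en-2-yn-4-ol | CC#C[C@H](O)C/C(C)=C/Cc1cc(O[Si](C)(C)C(C)(C)C)cc(C)c1O[Si](C)(C)C(C)(C)C | intermediate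
11 | 5-bromo-2-methylpent-2-ene | CC(C)=CCCBr | starting material
12 | (2E)-5-bromo-2-methylpent-2-en-1-ol | OC/C(C)=C/CCBr | intermediate
13 | (2E)-1,5-dibromo-2-methylpent-2-ene | BrC/C(C)=C/CCBr | intermediate
14 | 3-methylfuran-2(5H)-one | CC1=CCOC1=O | starting material
15 | 3-methyl-2-(trimethylsilyloxy)furan | Cc1ccoc1O[Si](C)(C)C | intermediate
16 | 5-[(2E)-5-bromo-2-methylpent-2-en-1-yl]-3-methylfuran-2(5H)-one (racemic) | CC1=CC(C/C(C)=C/CCBr)OC1=O | intermediate
17 | 5-[(2E)-5-bromo-2-methylpent-2-en-1-yl]-3-methyl-2,5-dihydrofuran-2-ol | CC1=CC(C/C(C)=C/CCBr)OC1O | intermediate (not isolated)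
18 | 2-[(2E)-5-bromo-2-methylpent-2-en-1-yl]-4-methylfuran | BrCC/C=C(\C)Cc1cc(C)co1 | intermediate
19 | bromo[(3E)-4-methyl-5-(4-methylfuran-2-yl)pent-3-en-1-yl]magnesium | Br[Mg]CC/C=C(\C)Cc1cc(C)co1 | intermediate (not isolated)
20 | bromomagnesium (4R,6E)-8-[2,5-bis(tert-butyldimethylsilyloxy)-3-methylphenyl]-6-methyloct-6-en-2-yn-4-olate | CC#C[C@H](O[Mg]Br)C/C(C)=C/Cc1cc(O[Si](C)(C)C(C)(C)C)cc(C)c1O[Si](C)(C)C(C)(C)C | intermediate (not isolated)
21 | C6-bromomagnesio bromomagnesium alkoxide of 22 (chain cis to Mg at C6=C7) | C/C(=C(/[Mg]Br)[C@H](O[Mg]Br)C/C(C)=C/Cc1cc(O[Si](C)(C)C(C)(C)C)cc(C)c1O[Si](C)(C)C(C)(C)C)CC/C=C(\C)Cc1cc(C)co1 | intermediate (not isolated)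
22 | (2E,5R,6E,10E)-1-[2,5-bis(tert-butyldimethylsilyloxy)-3-methylphenyl]-3,7,11-trimethyl-12-(4-methylfuran-2-yl)dodeca-2,6,10-trien-5-ol | C/C(=C\[C@H](O)C/C(C)=C/Cc1cc(O[Si](C)(C)C(C)(C)C)cc(C)c1O[Si](C)(C)C(C)(C)C)CC/C=C(\C)Cc1cc(C)co1 | intermediate
23 | 2-[(2E,5R,6E,10E)-5-hydroxy-3,7,11-trimethyl-12-(4-methylfuran-2-yl)dodeca-2,6,10-trien-1-yl]-6-methylbenzene-1,4-diol | C/C(=C\[C@H](O)C/C(C)=C/Cc1cc(O)cc(C)c1O)CC/C=C(\C)Cc1cc(C)co1 | target

**Step count and risks**

Total step count: 12. Longest linear sequence: 6 steps (steps 6, 7, 9, 10, 11, 12).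

Steps most likely to fail:

1. Step 11. The alkyl–iron intermediate carries allylic β-hydrogens and may undergo β-hydride elimination, which would reduce the alkyne instead of alkylating it; regiocontrol may also be incomplete. The fallback sets out from 10 and 18 and returns at 23. Alcohol 10 is silylated (TBSCl, imidazole, DMF) to the tris(silyl) ether F1. Hydrozirconation with excess Cp2Zr(H)Cl (THF, rt to 40 °C, so that zirconium settles on the less hindered, methyl-bearing carbon) and iodinolysis with I2 give the (2E)-vinyl iodide F2. Bromide 18 is converted with Zn dust and LiCl (THF, 50 °C) into the alkylzinc bromide F3. Negishi coupling of F3 with F2 (Pd(dppf)Cl2, THF, rt), which retains olefin geometry, gives the tris(silyl) triene F4, and Bu4NF (THF, rt) removes all three silyl groups to give 23.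

2. Step 4. The small, linear alkynyl aldehyde may be discriminated poorly in the catalyst pocket, so facial selectivity could be low. The fallback sets out from 5 and 3 and returns at 10. But-2-ynal 5 is propargylated without stereocontrol (propargyl bromide, Zn, THF/aq. NH4Cl, Barbier conditions) to racemic hepta-1,5-diyn-4-ol F5. This is taken through the conditions of step 5 with bromide 3, by way of the racemic alkenylalane F6, to the racemic propargylic alcohol F7. Dess–Martin periodinane oxidation gives the ynone F8. Noyori asymmetric transfer hydrogenation with RuCl(p-cymene)[(R,R)-TsDPEN] in i-PrOH then sets the (R)-carbinol by reagent control and gives 10.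

3. Step 9. Ionisation gives an unsymmetrical allyl cation that may be captured at its secondary terminus or after loss of olefin geometry, and attack through C3 of the silyloxyfuran may compete. The fallback sets out from 13 and returns at 18. Chloroacetone is treated with HC≡CMgBr (THF, −78 °C) to give 1-chloro-2-methylbut-3-yn-2-ol F9, which KOH closes to 2-ethynyl-2-methyloxirane F10. Coupling of F10 with the allylic bromide of 13 (CuI, K2CO3, DMF, rt), an SN2 displacement at the primary allylic carbon that keeps the olefin geometry, gives the epoxy enyne F11. AuCl3-catalysed cycloisomerisation of the alkynyl oxirane (MeCN, rt) gives furan 18 directly.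

Further compounds
F1 | step 11 | tert-butyl{[(4R,6E)-8-[2,5-bis(tert-butyldimethylsilyloxy)-3-methylphenyl]-6-methyloct-6-en-2-yn-4-yl]oxy}dimethylsilane | CC#C[C@H](O[Si](C)(C)C(C)(C)C)C/C(C)=C/Cc1cc(O[Si](C)(C)C(C)(C)C)cc(C)c1O[Si](C)(C)C(C)(C)C
F2 | step 11 | (2E,4R,6E)-8-[2,5-bis(tert-butyldimethylsilyloxy)-3-methylphenyl]-4-(tert-butyldimethylsilyloxy)-2-iodo-6-methylocta-2,6-diene | C/C(I)=C\[C@H](O[Si](C)(C)C(C)(C)C)C/C(C)=C/Cc1cc(O[Si](C)(C)C(C)(C)C)cc(C)c1O[Si](C)(C)C(C)(C)C
F3 | step 11 | bromo[(3E)-4-methyl-5-(4-methylfuran-2-yl)pent-3-en-1-yl]zinc | Br[Zn]CC/C=C(\C)Cc1cc(C)co1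
F4 | step 11 | (2E,5R,6E,10E)-1-[2,5-bis(tert-butyldimethylsilyloxy)-3-methylphenyl]-5-(tert-butyldimethylsilyloxy)-3,7,11-trimethyl-12-(4-methylfuran-2-yl)dodeca-2,6,10-triene | C/C(=C\[C@H](O[Si](C)(C)C(C)(C)C)C/C(C)=C/Cc1cc(O[Si](C)(C)C(C)(C)C)cc(C)c1O[Si](C)(C)C(C)(C)C)CC/C=C(\C)Cc1cc(C)co1
F5 | step 4 | hepta-1,5-diyn-4-ol (racemic) | CC#CC(O)CC#C
F6 | step 4 | [(1E)-4-(dimethylalumanyloxy)-2-methylhept-1-en-5-yn-1-yl]dimethylalumane (racemic) | CC#CC(O[Al](C)C)C/C(C)=C/[Al](C)C
F7 | step 4 | (6E)-8-[2,5-bis(tert-butyldimethylsilyloxy)-3-methylphenyl]-6-methyloct-6-en-2-yn-4-ol (racemic) | CC#CC(O)C/C(C)=C/Cc1cc(O[Si](C)(C)C(C)(C)C)cc(C)c1O[Si](C)(C)C(C)(C)C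
F8 | step 4 | (6E)-8-[2,5-bis(tert-butyldimethylsilyloxy)-3-methylphenyl]-6-methyloct-6-en-2-yn-4-one | CC#CC(=O)C/C(C)=C/Cc1cc(O[Si](C)(C)C(C)(C)C)cc(C)c1O[Si](C)(C)C(C)(C)C
F9 | step 9 | 1-chloro-2-methylbut-3-yn-2-ol | CC(O)(CCl)C#C
F10 | step 9 | 2-ethynyl-2-methyloxirane | CC1(C#C)CO1
F11 | step 9 | 2-[(4E)-7-bromo-4-methylhept-4-en-1-yn-1-yl]-2-methyloxirane | CC1(C#CC/C(C)=C/CCBr)CO1
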